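The route rests on one disconnection, the C3–C4 bond of the pyran ring. C3 is a secondary carbinol flanked by benzylic C4 and by the quaternary, non-enolisable C2, which makes it the retron of a benzyl-metal addition to an α-quaternary aldehyde. A single cathodically driven, chromium-catalysed Nozaki–Hiyama–Kishi-type cyclisation forms C3–C4, closes the pyran ring onto the fully substituted methylphloroglucinol ring and sets the C3 stereocentre under ligand control. Its precursor 15 carries on one benzene ring a chloromethyl group, an O–CMe2–CHO tether ortho to it, the 3-phenylpropanoyl ketone and two benzyl-protected phenols; it is built from 2,6-dimethoxytoluene by C–H oxidation, O-alkylation and two electrophilic substitutions.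

Key step: step 9

Remark: ring atoms are numbered as in chroman (O1, C2–C4, C4a, C5–C8, C8a); the given SMILES corresponds to 3S, which requires attack of the benzyl carbon on the Si face of the aldehyde.
Remark: the arene of the target carries three oxygens (O1, O5, O7), one more than a 2-methylresorcinol unit; step 1 introduces the missing oxygen para to the methyl group of commercial 2,6-dimethoxytoluene (the dimethyl ether of 2-methylresorcinol).
Remark: methyl ethers are carried through the two Lewis-acid steps and exchanged for benzyl ethers once the ring is fully substituted; the labile benzylic chloride 15 is generated last, under anhydrous conditions, and electrolysed without storage.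
Remark: L* in step 9 is N-[2-(4-tert-butyl-4,5-dihydro-1,3-oxazol-2-yl)-6-methylphenyl]methanesulfonamide, used as whichever enantiomer (4S or 4R) a pilot run shows to direct Si-face attack.

Step 1
Reactants: 1 2,6-dimethoxytoluene (1,3-dimethoxy-2-methylbenzene)
Product: 3 3,5-dimethoxy-4-methylphenol, via aryl pinacol boronate 2 (not isolated)
Conditions: [Ir(cod)OMe]2 (1 mol%), 4,4′-di-tert-butyl-2,2′-bipyridine (2 mol%), B2pin2 (1.0 equiv), THF, 80 °C; then Oxone (KHSO5), acetone/H2O, 0 °C to rt
Reagents that add atoms: Oxone (potassium peroxymonosulfate), [K+].[O-]S(=O)(=O)OO (phenol oxygen of 3); bis(pinacolato)diboron, CC1(C)OB(OC1(C)C)B1OC(C)(C)C(C)(C)O1 (boryl group of intermediate 2 only)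
Why: Sterically governed iridium-catalysed C–H borylation should attack the only ring C–H of 1 without an ortho substituent (para to the methyl group), and oxidation of the C–B bond then gives the phenol at that position (C–H borylation–oxidation sequence).

Step 2
Reactants: 3 3,5-dimethoxy-4-methylphenol; 4 ethyl 2-bromo-2-methylpropanoate
Product: 5 ethyl 2-(3,5-dimethoxy-4-methylphenoxy)-2-methylpropanoate
Conditions: Cs2CO3, DMF, 60 °C
Reagents that add atoms: none
Why: Williamson ether synthesis, in which the unhindered phenoxide of 3 (two ortho hydrogens) displaces bromide from the tertiary α-bromo ester, the standard way to 2-aryloxy-2-methylpropanoates.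

Step 3
Reactants: 5 ethyl 2-(3,5-dimethoxy-4-methylphenoxy)-2-methylpropanoate; 6 3-phenylpropanoyl chloride
Product: 7 ethyl 2-[3,5-dimethoxy-4-methyl-2-(3-phenylpropanoyl)phenoxy]-2-methylpropanoate
Conditions: SnCl4 (2.2 equiv), CH2Cl2, −10 °C to rt
Reagents that add atoms: none
Why: Friedel–Crafts acylation; the two free ring positions of 5 are equivalent and each is ortho, ortho and para to an oxygen donor, so a single mono-ketone should form, and the acyl group then deactivates the ring against a second acylation.

Step 4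
Reactants: 7 ethyl 2-[3,5-dimethoxy-4-methyl-2-(3-phenylpropanoyl)phenoxy]-2-methylpropanoate
Product: 9 ethyl 2-[2-formyl-3,5-dimethoxy-4-methyl-6-(3-phenylpropanoyl)phenoxy]-2-methylpropanoate, via chloro(methoxy)methyl arene 8 (not isolated)
Conditions: Cl2CHOMe (1.5 equiv), TiCl4 (3 equiv), CH2Cl2, −10 °C to rt; aq. HCl work-up
Reagents that add atoms: dichloromethyl methyl ether, COC(Cl)Cl (formyl carbon); water, O (carbonyl oxygen, on hydrolysis of 8)
Why: Rieche formylation; the strongly electrophilic Cl2CHOMe–TiCl4 pair should attack the single remaining ring position, still activated by three ether oxygens and meta to the ketone, and the α-chloro ether is hydrolysed to the aldehyde on work-up.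

Step 5
Reactants: 9 ethyl 2-[2-formyl-3,5-dimethoxy-4-methyl-6-(3-phenylpropanoyl)phenoxy]-2-methylpropanoate
Product: 10 ethyl 2-[2-formyl-3,5-dihydroxy-4-methyl-6-(3-phenylpropanoyl)phenoxy]-2-methylpropanoate
Conditions: BCl3 (4 equiv), CH2Cl2, −78 to 0 °C; aq. work-up
Reagents that add atoms: none
Why: Chelation-assisted ether cleavage; each methoxy group is ortho to a carbonyl group and is demethylated through a boron chelate, whereas the aryl tert-alkyl ether should survive because its α-ester carbon allows neither SN2 nor SN1 cleavage.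

Step 6
Reactants: 10 ethyl 2-[2-formyl-3,5-dihydroxy-4-methyl-6-(3-phenylpropanoyl)phenoxy]-2-methylpropanoate
Product: 11 ethyl 2-[3,5-bis(benzyloxy)-2-formyl-4-methyl-6-(3-phenylpropanoyl)phenoxy]-2-methylpropanoate
Conditions: BnBr (2.5 equiv), K2CO3, nBu4NI (cat.), DMF, 60 °C
Reagents that add atoms: benzyl bromide, BrCc1ccccc1
Why: Williamson etherification of both phenoxides; K2CO3 is too weak to enolise the ketone, and benzyl ethers are chosen because they withstand the remaining steps and leave by neutral hydrogenolysis at the end.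

Step 7
Reactants: 11 ethyl 2-[3,5-bis(benzyloxy)-2-formyl-4-methyl-6-(3-phenylpropanoyl)phenoxy]-2-methylpropanoate
Product: 13 2-[3,5-bis(benzyloxy)-2-(hydroxymethyl)-4-methyl-6-(3-phenylpropanoyl)phenoxy]-2-methylpropanoic acid, via hydroxy ester 12 (not isolated)
Conditions: NaBH4 (1.0 equiv), THF/MeOH, −10 °C; then LiOH, H2O, 40 °C; cold 0.5 M HCl to pH 4
Reagents that add atoms: lithium hydroxide, [Li+].[OH-] (one oxygen of the carboxyl group)
Why: Chemoselective borohydride reduction of the aldehyde beside the doubly ortho-substituted aryl ketone and the hindered ester, followed in the same flask by saponification of the ethyl ester, which leaves ketone, benzyl ethers and benzylic alcohol untouched.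

Step 8
Reactants: 13 2-[3,5-bis(benzyloxy)-2-(hydroxymethyl)-4-methyl-6-(3-phenylpropanoyl)phenoxy]-2-methylpropanoic acid
Product: 15 2-[3,5-bis(benzyloxy)-2-(chloromethyl)-4-methyl-6-(3-phenylpropanoyl)phenoxy]-2-methylpropanal, via chloro acid chloride 14 (not isolated)
Conditions: SOCl2 (3 equiv), DMF (cat.), CH2Cl2, 0 °C to rt; evaporate; LiAlH(OtBu)3 (1.05 equiv), THF, −78 °C; cold neutral work-up, crude 15 used at once
Reagents that add atoms: thionyl chloride, O=S(Cl)Cl (chlorine atoms of 14 and 15)
Why: Thionyl chloride should convert the electron-rich benzylic alcohol into the chloride and the acid into the acid chloride (as for fibrate-type 2-aryloxy-2-methylpropanoic acids), and the bulky alkoxyaluminium hydride at −78 °C then reduces only the acid chloride to the aldehyde (partial reduction of an acid chloride), so that chloride and aldehyde appear together without any aqueous acid.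

Step 9
Reactants: 15 2-[3,5-bis(benzyloxy)-2-(chloromethyl)-4-methyl-6-(3-phenylpropanoyl)phenoxy]-2-methylpropanal
Product: 17 1-[(3S)-5,7-bis(benzyloxy)-3-hydroxy-2,2,6-trimethyl-3,4-dihydro-2H-chromen-8-yl]-3-phenylpropan-1-one, via trimethylsilyl ether 16 (not isolated)
Conditions: CrCl3·3THF (15 mol%), L* (18 mol%), Et3N (18 mol%), Me3SiCl (2 equiv), nBu4NPF6 (0.1 M), THF/MeCN, divided cell, graphite-felt cathode held at the potential of the trivalent/divalent chromium couple, Zn anode, rt, 2.2 F/mol; then 1 M HCl, THF, 0 °C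
Reagents that add atoms: chlorotrimethylsilane, C[Si](C)(C)Cl (silyl group of intermediate 16 only)
Why: Proposed new method: the cathode reduces the ligated CrCl3 to divalent chromium; one divalent chromium takes the chlorine atom from the benzylic C–Cl bond of 15, a second traps the benzyl radical as a trivalent benzylchromium, and this adds to the tethered aldehyde before Me3SiCl silylates the chromium alkoxide and frees trivalent chromium for the next cathodic reduction. The closest known reaction types are electrochemically turned-over catalytic Nozaki–Hiyama–Kishi couplings, stoichiometric benzylchromium additions to aldehydes and ligand-controlled enantioselective chromium allylations; a catalytic, enantioselective, intramolecular benzyl transfer has not been shown. The pyran ring closes in the 6-exo-trig mode (new C3–C4 bond; ring atoms C4, C4a, C8a, O1, C2, C3), helped by the gem-dimethyl group at C2. The C3 stereocentre is set by the chiral sulfonamide–oxazoline ligand on chromium, which has to deliver the benzyl carbon to the Si face of the aldehyde to give 3S. The step needs selectivity for the aldehyde over the C8 ketone and over direct cathodic reduction: organochromium reagents strongly prefer aldehydes, the ketone is shielded by two ortho substituents and is meta to the benzyl carbon so that no ring could form, the aldehyde is α-quaternary and cannot enolise, and the chromium couple lies well positive of the reduction of ketone, aldehyde and C–Cl bond.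

Step 10
Reactants: 17 1-[(3S)-5,7-bis(benzyloxy)-3-hydroxy-2,2,6-trimethyl-3,4-dihydro-2H-chromen-8-yl]-3-phenylpropan-1-one
Product: 18 1-[(3S)-3,5,7-trihydroxy-2,2,6-trimethyl-3,4-dihydro-2H-chromen-8-yl]-3-phenylpropan-1-one (the target)
Conditions: H2 (1 atm), 10% Pd/C, EtOAc, rt
Reagents that add atoms: none
Why: Hydrogenolysis of the two benzyl aryl ethers over palladium on carbon; the C3 carbinol is not benzylic and the hindered aryl ketone should not be reduced under these mild conditions, so the C3 configuration and the carbonyl group are kept.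

Compound list
1 | 2,6-dimethoxytoluene | COc1cccc(OC)c1C | starting material
2 | 2-(3,5-dimethoxy-4-methylphenyl)-4,4,5,5-tetramethyl-1,3,2-dioxaborolane | COc1cc(B2OC(C)(C)C(C)(C)O2)cc(OC)c1C | intermediate
3 | 3,5-dimethoxy-4-methylphenol | COc1cc(O)cc(OC)c1C | intermediate
4 | ethyl 2-bromo-2-methylpropanoate | CCOC(=O)C(C)(C)Br | starting material
5 | ethyl 2-(3,5-dimethoxy-4-methylphenoxy)-2-methylpropanoate | CCOC(=O)C(C)(C)Oc1cc(OC)c(C)c(OC)c1 | intermediate
6 | 3-phenylpropanoyl chloride | O=C(Cl)CCc1ccccc1 | starting material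
7 | ethyl 2-[3,5-dimethoxy-4-methyl-2-(3-phenylpropanoyl)phenoxy]-2-methylpropanoate | CCOC(=O)C(C)(C)Oc1cc(OC)c(C)c(OC)c1C(=O)CCc1ccccc1 | intermediate
8 | ethyl 2-{2-[chloro(methoxy)methyl]-3,5-dimethoxy-4-methyl-6-(3-phenylpropanoyl)phenoxy}-2-methylpropanoate | CCOC(=O)C(C)(C)Oc1c(C(Cl)OC)c(OC)c(C)c(OC)c1C(=O)CCc1ccccc1 | intermediate
9 | ethyl 2-[2-formyl-3,5-dimethoxy-4-methyl-6-(3-phenylpropanoyl)phenoxy]-2-methylpropanoate | CCOC(=O)C(C)(C)Oc1c(C=O)c(OC)c(C)c(OC)c1C(=O)CCc1ccccc1 | intermediate
10 | ethyl 2-[2-formyl-3,5-dihydroxy-4-methyl-6-(3-phenylpropanoyl)phenoxy]-2-methylpropanoate | CCOC(=O)C(C)(C)Oc1c(C=O)c(O)c(C)c(O)c1C(=O)CCc1ccccc1 | intermediate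
11 | ethyl 2-[3,5-bis(benzyloxy)-2-formyl-4-methyl-6-(3-phenylpropanoyl)phenoxy]-2-methylpropanoate | CCOC(=O)C(C)(C)Oc1c(C=O)c(OCc2ccccc2)c(C)c(OCc2ccccc2)c1C(=O)CCc1ccccc1 | intermediate
12 | ethyl 2-[3,5-bis(benzyloxy)-2-(hydroxymethyl)-4-methyl-6-(3-phenylpropanoyl)phenoxy]-2-methylpropanoate | CCOC(=O)C(C)(C)Oc1c(CO)c(OCc2ccccc2)c(C)c(OCc2ccccc2)c1C(=O)CCc1ccccc1 | intermediate
13 | 2-[3,5-bis(benzyloxy)-2-(hydroxymethyl)-4-methyl-6-(3-phenylpropanoyl)phenoxy]-2-methylpropanoic acid | OC(=O)C(C)(C)Oc1c(CO)c(OCc2ccccc2)c(C)c(OCc2ccccc2)c1C(=O)CCc1ccccc1 | intermediate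
14 | 2-[3,5-bis(benzyloxy)-2-(chloromethyl)-4-methyl-6-(3-phenylpropanoyl)phenoxy]-2-methylpropanoyl chloride | ClC(=O)C(C)(C)Oc1c(CCl)c(OCc2ccccc2)c(C)c(OCc2ccccc2)c1C(=O)CCc1ccccc1 | intermediate
15 | 2-[3,5-bis(benzyloxy)-2-(chloromethyl)-4-methyl-6-(3-phenylpropanoyl)phenoxy]-2-methylpropanal | O=CC(C)(C)Oc1c(CCl)c(OCc2ccccc2)c(C)c(OCc2ccccc2)c1C(=O)CCc1ccccc1 | intermediate
16 | 1-{(3S)-5,7-bis(benzyloxy)-2,2,6-trimethyl-3-[(trimethylsilyl)oxy]-3,4-dihydro-2H-chromen-8-yl}-3-phenylpropan-1-one | Cc1c(OCc3ccccc3)c2c(c(C(=O)CCc4ccccc4)c1OCc5ccccc5)OC(C)(C)[C@@H](O[Si](C)(C)C)C2 | intermediate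
17 | 1-[(3S)-5,7-bis(benzyloxy)-3-hydroxy-2,2,6-trimethyl-3,4-dihydro-2H-chromen-8-yl]-3-phenylpropan-1-one | Cc1c(OCc3ccccc3)c2c(c(C(=O)CCc4ccccc4)c1OCc5ccccc5)OC(C)(C)[C@@H](O)C2 | intermediate
18 | 1-[(3S)-3,5,7-trihydroxy-2,2,6-trimethyl-3,4-dihydro-2H-chromen-8-yl]-3-phenylpropan-1-one | Cc1c(O)c2c(c(C(=O)CCc3ccccc3)c1O)OC(C)(C)[C@@H](O)C2 | target

Total step count: 10. Longest linear sequence: 10 steps (1 to 18).

Steps most likely to fail

Step 9. The chromium cycle may turn over poorly, the benzyl radical may dimerise, the labile chloride may ionise, or the ligand may give poor facial selectivity in the ring closure. The fallback sets out from 15, returns at 18 and uses known reactions only. PPh3 (MeCN, rt) quaternises the reactive benzylic chloride to {[2,4-bis(benzyloxy)-3-methyl-6-[(2-methyl-1-oxopropan-2-yl)oxy]-5-(3-phenylpropanoyl)phenyl]methyl}triphenylphosphonium chloride F1. K2CO3 (CH2Cl2/H2O or THF) then forms the benzylic ylide, which closes onto the tethered aldehyde in an intramolecular Wittig reaction to give the chromene 1-[5,7-bis(benzyloxy)-2,2,6-trimethyl-2H-chromen-8-yl]-3-phenylpropan-1-one F2. Jacobsen–Katsuki epoxidation with [(S,S)-N,N′-bis(3,5-di-tert-butylsalicylidene)-1,2-cyclohexanediaminato]MnCl, NaOCl and 4-phenylpyridine N-oxide in CH2Cl2 at 0 °C should give, by analogy with simple 2,2-dimethylchromenes, 1-[(3S,4S)-5,7-bis(benzyloxy)-3,4-epoxy-2,2,6-trimethyl-3,4-dihydro-2H-chromen-8-yl]-3-phenylpropan-1-one F3. This acid-sensitive epoxide would be hydrogenated crude (H2, Pd/C, EtOAc); hydrogenolysis of the benzylic C4–O bond and of both benzyl ethers gives 18 with C3 unchanged. The stereocentre then comes from an established catalyst-controlled epoxidation and not from the C–C bond formation.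

Step 8. The hydroxy acid may lactonise on activation, or the benzylic chloride may be lost during the hydride reduction and its work-up. The fallback sets out from 13 and returns at 15; it carries the benzylic oxygen as an acetate, so that the aldehyde can be made and purified before the chloride exists. Ac2O/pyridine/DMAP at 0 °C, followed by brief aqueous hydrolysis of the mixed anhydride, gives 2-[2-(acetoxymethyl)-3,5-bis(benzyloxy)-4-methyl-6-(3-phenylpropanoyl)phenoxy]-2-methylpropanoic acid F4. 1-Chloro-N,N,2-trimethylprop-1-en-1-amine (CH2Cl2, rt) gives the acid chloride 2-[2-(acetoxymethyl)-3,5-bis(benzyloxy)-4-methyl-6-(3-phenylpropanoyl)phenoxy]-2-methylpropanoyl chloride F5 under neutral conditions. LiAlH(OtBu)3 at −78 °C reduces it to the stable aldehyde [2,4-bis(benzyloxy)-3-methyl-6-[(2-methyl-1-oxopropan-2-yl)oxy]-5-(3-phenylpropanoyl)phenyl]methyl acetate F6. Dry HCl in dioxane/CH2Cl2 at 0 °C then exchanges the acetate of this trialkoxybenzyl ester for chloride by SN1 ionisation, immediately before the electrolysis, to give 15.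

Step 4. Electrophilic attack at the last, doubly flanked position of the acyl-deactivated triether may be sluggish, or may be diverted to the enolisable ketone or to partial ether cleavage. The fallback sets out from 7 and returns at 10; it inverts the order of demethylation and formylation so that a free phenol directs the formylation. BBr3 (CH2Cl2, −78 to 0 °C) cleaves both methyl ethers to give ethyl 2-[3,5-dihydroxy-4-methyl-2-(3-phenylpropanoyl)phenoxy]-2-methylpropanoate F7. Magnesium-mediated ortho-formylation of the phenol (MgCl2, Et3N, paraformaldehyde, MeCN, reflux) then places the formyl group at the only free position, ortho to the 5-hydroxyl group, to give 10.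

Further compounds
F1 | step 9 | {[2,4-bis(benzyloxy)-3-methyl-6-[(2-methyl-1-oxopropan-2-yl)oxy]-5-(3-phenylpropanoyl)phenyl]methyl}triphenylphosphonium chloride | O=CC(C)(C)Oc1c(C[P+](c2ccccc2)(c2ccccc2)c2ccccc2)c(OCc2ccccc2)c(C)c(OCc2ccccc2)c1C(=O)CCc1ccccc1.[Cl-]
F2 | step 9 | 1-[5,7-bis(benzyloxy)-2,2,6-trimethyl-2H-chromen-8-yl]-3-phenylpropan-1-one | Cc1c(OCc3ccccc3)c2c(c(C(=O)CCc4ccccc4)c1OCc5ccccc5)OC(C)(C)C=C2
F3 | step 9 | 1-[(3S,4S)-5,7-bis(benzyloxy)-3,4-epoxy-2,2,6-trimethyl-3,4-dihydro-2H-chromen-8-yl]-3-phenylpropan-1-one | Cc1c(OCc3ccccc3)c2c(c(C(=O)CCc4ccccc4)c1OCc5ccccc5)OC(C)(C)[C@H]6O[C@@H]26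
F4 | step 8 | 2-[2-(acetoxymethyl)-3,5-bis(benzyloxy)-4-methyl-6-(3-phenylpropanoyl)phenoxy]-2-methylpropanoic acid | OC(=O)C(C)(C)Oc1c(COC(C)=O)c(OCc2ccccc2)c(C)c(OCc2ccccc2)c1C(=O)CCc1ccccc1
F5 | step 8 | 2-[2-(acetoxymethyl)-3,5-bis(benzyloxy)-4-methyl-6-(3-phenylpropanoyl)phenoxy]-2-methylpropanoyl chloride | ClC(=O)C(C)(C)Oc1c(COC(C)=O)c(OCc2ccccc2)c(C)c(OCc2ccccc2)c1C(=O)CCc1ccccc1
F6 | step 8 | [2,4-bis(benzyloxy)-3-methyl-6-[(2-methyl-1-oxopropan-2-yl)oxy]-5-(3-phenylpropanoyl)phenyl]methyl acetate | O=CC(C)(C)Oc1c(COC(C)=O)c(OCc2ccccc2)c(C)c(OCc2ccccc2)c1C(=O)CCc1ccccc1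
F7 | step 4 | ethyl 2-[3,5-dihydroxy-4-methyl-2-(3-phenylpropanoyl)phenoxy]-2-methylpropanoate | CCOC(=O)C(C)(C)Oc1cc(O)c(C)c(O)c1C(=O)CCc1ccccc1
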